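**Strategy.** Each butenolide is cut back to a spiro cyclobutenone: O1 of each lactone is inserted later between C2 and the spiro carbon C5. C5 and C5′, two adjacent carbons of the central cyclobutane, are therefore ketene termini, and C3/C4 of each lactone are the two carbons of an alkynyl ether. The key step joins one cyclobutane-1,2-bis(ketene) with two ynol ethers in a double (2+2) cycloaddition, forming four C–C bonds, both spiro rings and both spiro stereocentres at once. Its precursors are a C2-symmetric trans-3,4-bis(silyloxy)cyclobutane-1,2-dicarbonyl dichloride, made from the cis,trans,cis dianhydride, and a 3-silyloxyhex-1-ynyl ether used as both enantiomers.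

Key step: step 11

Assumption: quinidine is taken to open each anhydride ring so as to give the (1R,2R,3R,4R) diacid diester 2; if the sense of induction is the opposite one, quinine, its pseudo-enantiomer, takes its place.

Remark: the ynol ether carries a benzyl group on oxygen so that the tetronates formed later can be unmasked by neutral hydrogenolysis; ring oxygens carry TES and side-chain oxygens TBS so that the ring ethers can be cleaved first.

Remark: the target has one (S)- and one (R)-side chain on a C2-symmetric core, so the two ketene groups are homotopic and no one-pot addition can steer which enantiomer goes where. The racemic ynol ether is therefore used, and the heterochiral adduct, a single enantiomer because the core is enantiopure, is isolated.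

Step 1
Reactants: 1 cyclobutane-1,2,3,4-tetracarboxylic 1,2:3,4-dianhydride (cis,trans,cis isomer, achiral)
Product: 2 (1R,2R,3R,4R)-3,4-bis(methoxycarbonyl)cyclobutane-1,2-dicarboxylic acid (acids trans to each other, each acid cis to the ester on its other neighbour, esters trans)
Conditions: MeOH (6 equiv), quinidine (2.2 equiv), toluene, −55 °C; then 1 M HCl
Reagents that add atoms: methanol, CO
Why: Cinchona-alkaloid-mediated enantioselective alcoholysis of a meso anhydride, applied twice: the alkaloid acts as chiral general base and directs methanol to one of the two enantiotopic carbonyl groups of each anhydride, and because the carbonyl groups selected in the two rings are related by the molecular C2 axis the product is the C2-symmetric 1,2-diacid 3,4-diester, which fixes the absolute configuration of the four existing ring stereocentres (the achiral 1,3-diacid isomer is removed by crystallization).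

Step 2
Reactants: 2 (1R,2R,3R,4R)-3,4-bis(methoxycarbonyl)cyclobutane-1,2-dicarboxylic acid
Product: 4 dimethyl (1R,2R,3R,4R)-3,4-diacetylcyclobutane-1,2-dicarboxylate, via diacid dichloride 3 (not isolated)
Conditions: (COCl)2, DMF (cat.), CH2Cl2, 0 °C to rt; then Me2CuLi, Et2O, −78 °C
Reagents that add atoms: lithium dimethylcuprate, [Li+].C[Cu-]C
Why: Acid chloride formation followed by ketone synthesis from an acyl chloride and a lithium dialkylcuprate, which stops at the ketone and leaves the methyl esters alone at −78 °C, so that no stereocentre is touched.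

Step 3
Reactants: 4 dimethyl (1R,2R,3R,4R)-3,4-diacetylcyclobutane-1,2-dicarboxylate
Product: 5 dimethyl (1S,2S,3S,4S)-3,4-diacetoxycyclobutane-1,2-dicarboxylate
Conditions: mCPBA, CH2Cl2, 40 °C
Reagents that add atoms: meta-chloroperbenzoic acid (mCPBA), OOC(=O)c1cccc(Cl)c1
Why: Baeyer–Villiger oxidation of a methyl ketone, in which the secondary cyclobutyl carbon migrates in preference to methyl and with retention, so each acetyl group becomes an acetoxy group on the same face.

Step 4
Reactants: 5 dimethyl (1S,2S,3S,4S)-3,4-diacetoxycyclobutane-1,2-dicarboxylate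
Product: 6 dimethyl (1S,2S,3S,4S)-3,4-dihydroxycyclobutane-1,2-dicarboxylate
Conditions: AcCl (cat.), MeOH, 0 °C to rt
Reagents that add atoms: none
Why: Acid-catalysed transesterification removes the acetates without forming an alkoxide (which could open the β-hydroxy ester by retro-aldol cleavage) and is degenerate at the methyl esters.

Step 5
Reactants: 6 dimethyl (1S,2S,3S,4S)-3,4-dihydroxycyclobutane-1,2-dicarboxylate
Product: 7 dimethyl (1S,2S,3S,4S)-3,4-bis(triethylsilyloxy)cyclobutane-1,2-dicarboxylate
Conditions: Et3SiCl, imidazole, DMF, 0 °C to rt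
Reagents that add atoms: chlorotriethylsilane, CC[Si](Cl)(CC)CC
Why: Standard silylation of secondary alcohols with a silyl chloride and imidazole; the silyl ethers block retro-aldol opening and later shield one face of each ketene.

Step 6
Reactants: 7 dimethyl (1S,2S,3S,4S)-3,4-bis(triethylsilyloxy)cyclobutane-1,2-dicarboxylate
Product: 8 (1S,2S,3S,4S)-3,4-bis(triethylsilyloxy)cyclobutane-1,2-dicarboxylic acid
Conditions: LiOH, THF/H2O, 0 °C to rt; then dilute HCl to pH 4, 0 °C
Reagents that add atoms: lithium hydroxide, [Li+].[OH-]
Why: Ester saponification at low temperature, tolerated by the silyl ethers; any epimerization at the carboxyl-bearing carbons is harmless because both become sp2 in step 11.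

Step 7
Reactants: 8 (1S,2S,3S,4S)-3,4-bis(triethylsilyloxy)cyclobutane-1,2-dicarboxylic acid
Product: 9 (1S,2S,3S,4S)-3,4-bis(triethylsilyloxy)cyclobutane-1,2-dicarbonyl dichloride (COCl groups trans, OTES groups trans)
Conditions: 1-chloro-N,N,2-trimethylprop-1-en-1-amine, CH2Cl2, 0 °C to rt; used crude
Reagents that add atoms: 1-chloro-N,N,2-trimethylprop-1-en-1-amine, CC(C)=C(Cl)N(C)C
Why: Acid chloride formation with an α-chloroenamine proceeds under neutral conditions without free HCl, so the acid-labile silyl ethers survive.

Step 8
Reactants: 10 benzyl alcohol; 11 trichloroethylene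
Product: 12 benzyl (E)-1,2-dichlorovinyl ether
Conditions: KH, THF, 0 °C; then Cl2C=CHCl, −50 °C to rt
Reagents that add atoms: none
Why: Net addition–elimination of an alkoxide on trichloroethylene (through dichloroacetylene formed in situ), the established entry to 1,2-dichlorovinyl ethers as ynol ether precursors; the alkene geometry is of no consequence.

Step 9
Reactants: 12 benzyl (E)-1,2-dichlorovinyl ether; 13 butanal
Product: 15 rac-1-(benzyloxy)hex-1-yn-3-ol, via lithium benzyloxyacetylide 14 (not isolated)
Conditions: n-BuLi (2.2 equiv), THF, −78 to −40 °C; then PrCHO, −78 °C; pH 7 buffer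
Reagents that add atoms: none
Why: Dehydrochlorination and chlorine–lithium exchange give the lithium alkoxyacetylide, whose 1,2-addition to the aldehyde forms the propargylic carbinol as a racemate, both enantiomers of which are needed.

Step 10
Reactants: 15 rac-1-(benzyloxy)hex-1-yn-3-ol
Product: 16 rac-1-(benzyloxy)-3-(tert-butyldimethylsilyloxy)hex-1-yne (equimolar (S)- and (R)-ether)
Conditions: TBSCl, imidazole, DMF, rt
Reagents that add atoms: tert-butylchlorodimethylsilane, CC(C)(C)[Si](C)(C)Cl
Why: Silylation of a secondary propargylic alcohol under basic conditions, which the acid-sensitive ynol ether tolerates.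

Step 11
Reactants: 9 (1S,2S,3S,4S)-3,4-bis(triethylsilyloxy)cyclobutane-1,2-dicarbonyl dichloride; 16 rac-1-(benzyloxy)-3-(tert-butyldimethylsilyloxy)hex-1-yne (2.2 equiv; one (S)- and one (R)-molecule are taken up)
Product: 18 dispiro bis(3-benzyloxycyclobut-2-enone) with one (S)- and one (R)-1-(TBSO)butyl group at C2 of the enones (central trans-bis(OTES)cyclobutane; at each spiro carbon the benzyloxy-bearing carbon is trans and the carbonyl carbon cis to the neighbouring OTES), via bis-ketene 17 (not isolated)
Conditions: Et3N (2.4 equiv, slow addition), CH2Cl2, 0 °C to 35 °C; chromatography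
Reagents that add atoms: none
Why: Triethylamine dehydrochlorinates both acyl chlorides to ketenes (formally bis-ketene 17, more likely one site after the other), and each ketene is attacked at its central carbon, in the ketene plane, by the side-chain-bearing carbon of an ynol ether (the carbon β to oxygen) to give a 1,4-zwitterion made of an enolate and an alkoxy-stabilised vinyl cation. The closest known reaction is the (2+2) cycloaddition of dialkylketenes generated in situ with 1-alkoxyalkynes, which gives 3-alkoxycyclobut-2-enones. Each four-membered ring closes by 4-exo-dig attack of the enolate carbon (the cyclobutane carbon) on the oxocarbenium-like carbon, so the benzyloxy-bearing carbon becomes bonded to the spiro carbon and the side chain sits next to the carbonyl group; this head-to-tail orientation follows from the polarity of both partners. Each new spiro stereocentre is controlled by the OTES group on the adjacent ring carbon: the ring closes on the face of the planar ketene carbon away from that group (for the second ring also away from the benzyloxy-bearing carbon of the first ring), which puts every C(OBn) trans and every C=O cis to the neighbouring OTES and gives the C2-symmetric core. The step must also take up one (S)- and one (R)-ether: on a C2-symmetric bis-ketene this pairing is statistical (at best half of the adducts), and the unsymmetrical heterochiral adduct 18 is separated by chromatography from the two C2-symmetric homochiral diastereomers, which fixes the (S) and the (R) carbinol centre of the side chains. Slow addition of the base keeps the ketene concentration low against dimerization, loss of silyloxide from the β-position would have to form a cyclobutene and is therefore slow, and the temperature stays below 40 °C because benzyl alkynyl ethers rearrange on heating.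

Step 12
Reactants: 18 dispiro bis(3-benzyloxycyclobut-2-enone)
Product: 19 dispiro bis(4-benzyloxybutenolide) (bis benzyl tetronate; at each spiro carbon O1 takes the place of the former carbonyl carbon, cis to the neighbouring OTES)
Conditions: mCPBA, CH2Cl2, 0 °C to rt
Reagents that add atoms: meta-chloroperbenzoic acid (mCPBA), OOC(=O)c1cccc(Cl)c1
Why: Proposed new method: Baeyer–Villiger oxidation of a 3-alkoxycyclobut-2-enone (a vinylogous ester), in which the peracid should still add to the carbonyl group because the four-ring ketone loses angle strain on forming the tetrahedral Criegee adduct, and the fully substituted spiro carbon should migrate in preference to the sp2 carbon and with retention, so that the spiro configuration passes unchanged to C5 of each lactone; the closest known reactions are the Baeyer–Villiger ring expansion of 4,4-disubstituted cyclobutenones to 5,5-disubstituted butenolides and of 3-alkoxycyclobutanones to γ-lactones.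

Step 13
Reactants: 19 dispiro bis(4-benzyloxybutenolide)
Product: 20 dispiro bis(tetronic acid) (4-hydroxybutenolides; ring OTES and side-chain OTBS unchanged)
Conditions: H2 (1 atm), Pd/C, EtOAc, rt; used at once
Reagents that add atoms: none
Why: Hydrogenolysis of the O-benzyl group of a vinylogous carbonate is fast and neutral, while the tetrasubstituted push–pull alkenes and the silyl ethers are inert in ethyl acetate.

Step 14
Reactants: 20 dispiro bis(tetronic acid)
Product: 21 dispiro bis(4-bromobutenolide) with ring OTES and side-chain OTBS groups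
Conditions: (COBr)2, DMF, 2,6-lutidine, CH2Cl2, 0 °C
Reagents that add atoms: oxalyl bromide, O=C(Br)C(Br)=O
Why: Vilsmeier-type halogenation of a vinylogous acid (tetronic acid to 4-bromobutenolide through the O-iminium salt and addition–elimination of bromide), buffered with a hindered pyridine so that no free HBr reaches the silyl ethers.

Step 15
Reactants: 21 dispiro bis(4-bromobutenolide) with ring OTES groups
Product: 22 ring trans-diol of the dispiro bis(4-bromobutenolide) (side-chain OTBS kept; each OH cis to O1 of the neighbouring lactone)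
Conditions: PPTS, MeOH/CH2Cl2, 0 °C to rt
Reagents that add atoms: none
Why: Acid-catalysed methanolysis cleaves triethylsilyl ethers much faster than tert-butyldimethylsilyl ethers, and the non-basic medium avoids ring alkoxides, which could open the cyclobutane by a vinylogous retro-aldol reaction.

Step 16
Reactants: 22 ring trans-diol of the dispiro bis(4-bromobutenolide)
Product: 24 tetrabromide bis(TBS ether) (ring bromides trans to each other and each cis to C4 of the neighbouring lactone), via ring bis-triflate 23 (not isolated)
Conditions: Tf2O, 2,6-lutidine, CH2Cl2, −40 °C; then Bu4NBr, toluene, rt to 40 °C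
Reagents that add atoms: tetrabutylammonium bromide, CCCC[N+](CCCC)(CCCC)CCCC.[Br-]
Why: Triflation and twofold SN2 displacement by bromide with inversion at each carbinol carbon, the double inversion known for vicinal trans-bis-triflates; after the first substitution the new bromine is cis to the remaining triflate and cannot participate, so the second substitution also inverts, and elimination towards the spiro carbons is impossible because they carry no hydrogen.

Step 17
Reactants: 24 tetrabromide bis(TBS ether)
Product: 25 tetrabromide diol with one (S)- and one (R)-1-hydroxybutyl side chain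
Conditions: HF (48% aq.), MeCN, 0 °C to rt
Reagents that add atoms: none
Why: Acidic fluoride cleavage of silyl ethers avoids basic fluoride sources, which could attack the bromobutenolides or eliminate HBr.

Step 18
Reactants: 25 tetrabromide diol
Product: 26 target, (5S,6S,11R,12R)-3-[(1S)-1-acetoxybutyl]-9-[(1R)-1-acetoxybutyl]-4,10,11,12-tetrabromo-1,7-dioxadispiro[4.0.4.2]dodeca-3,9-diene-2,8-dione
Conditions: Ac2O, TMSOTf (cat.), CH2Cl2, −10 °C
Reagents that add atoms: acetic anhydride, CC(=O)OC(C)=O
Why: Acid-catalysed acylation esterifies both secondary alcohols without an amine nucleophile that could substitute the vinylic bromides, and it does not touch the carbinol configuration.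

**Compound list**

1 | cyclobutane-1,2,3,4-tetracarboxylic 1,2:3,4-dianhydride (cis,trans,cis) | O=C1OC(=O)[C@H]2[C@@H]1[C@@H]3C(=O)OC(=O)[C@H]23 | starting material
2 | (1R,2R,3R,4R)-3,4-bis(methoxycarbonyl)cyclobutane-1,2-dicarboxylic acid | COC(=O)[C@@H]1[C@H](C(O)=O)[C@@H](C(O)=O)[C@H]1C(=O)OC | intermediate
3 | dimethyl 3,4-bis(chlorocarbonyl)cyclobutane-1,2-dicarboxylate (configuration of 2) | COC(=O)[C@@H]1[C@H](C(Cl)=O)[C@@H](C(Cl)=O)[C@H]1C(=O)OC | intermediate
4 | dimethyl (1R,2R,3R,4R)-3,4-diacetylcyclobutane-1,2-dicarboxylate | COC(=O)[C@@H]1[C@H](C(C)=O)[C@@H](C(C)=O)[C@H]1C(=O)OC | intermediate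
5 | dimethyl (1S,2S,3S,4S)-3,4-diacetoxycyclobutane-1,2-dicarboxylate | COC(=O)[C@@H]1[C@H](OC(C)=O)[C@@H](OC(C)=O)[C@H]1C(=O)OC | intermediate
6 | dimethyl (1S,2S,3S,4S)-3,4-dihydroxycyclobutane-1,2-dicarboxylate | COC(=O)[C@@H]1[C@H](O)[C@@H](O)[C@H]1C(=O)OC | intermediate
7 | dimethyl (1S,2S,3S,4S)-3,4-bis(triethylsilyloxy)cyclobutane-1,2-dicarboxylate | COC(=O)[C@@H]1[C@H](O[Si](CC)(CC)CC)[C@@H](O[Si](CC)(CC)CC)[C@H]1C(=O)OC | intermediate
8 | (1S,2S,3S,4S)-3,4-bis(triethylsilyloxy)cyclobutane-1,2-dicarboxylic acid | OC(=O)[C@@H]1[C@H](O[Si](CC)(CC)CC)[C@@H](O[Si](CC)(CC)CC)[C@H]1C(O)=O | intermediate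
9 | (1S,2S,3S,4S)-3,4-bis(triethylsilyloxy)cyclobutane-1,2-dicarbonyl dichloride | ClC(=O)[C@@H]1[C@H](O[Si](CC)(CC)CC)[C@@H](O[Si](CC)(CC)CC)[C@H]1C(Cl)=O | intermediate
10 | benzyl alcohol | OCc1ccccc1 | starting material
11 | trichloroethylene | ClC=C(Cl)Cl | starting material
12 | benzyl (E)-1,2-dichlorovinyl ether | Cl/C=C(Cl)\OCc1ccccc1 | intermediate
13 | butanal | CCCC=O | starting material
14 | lithium (benzyloxy)ethynide | [Li]C#COCc1ccccc1 | intermediate
15 | rac-1-(benzyloxy)hex-1-yn-3-ol | CCCC(O)C#COCc1ccccc1 | intermediate
16 | rac-1-(benzyloxy)-3-(tert-butyldimethylsilyloxy)hex-1-yne (racemate, no stereodescriptor) | CCCC(O[Si](C)(C)C(C)(C)C)C#COCc1ccccc1 | intermediate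
17 | (3S,4S)-3,4-bis(triethylsilyloxy)cyclobutane-1,2-diylidene bis(ketene) | O=C=C1[C@H](O[Si](CC)(CC)CC)[C@@H](O[Si](CC)(CC)CC)C1=C=O | intermediate
18 | dispiro bis(3-benzyloxycyclobut-2-enone), (S)- and (R)-1-(TBSO)butyl at C2, ring trans-bis(OTES) | CCC[C@H](O[Si](C)(C)C(C)(C)C)C1=C(OCc3ccccc3)[C@@]2(C1=O)[C@H](O[Si](CC)(CC)CC)[C@@H](O[Si](CC)(CC)CC)[C@@]21C(=O)C([C@@H](CCC)O[Si](C)(C)C(C)(C)C)=C1OCc1ccccc1 | intermediate
19 | dispiro bis(4-benzyloxybutenolide) (bis benzyl tetronate) | CCC[C@H](O[Si](C)(C)C(C)(C)C)C1=C(OCc3ccccc3)[C@@]2(OC1=O)[C@H](O[Si](CC)(CC)CC)[C@@H](O[Si](CC)(CC)CC)[C@@]21OC(=O)C([C@@H](CCC)O[Si](C)(C)C(C)(C)C)=C1OCc1ccccc1 | intermediate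
20 | dispiro bis(tetronic acid) | CCC[C@H](O[Si](C)(C)C(C)(C)C)C1=C(O)[C@@]2(OC1=O)[C@H](O[Si](CC)(CC)CC)[C@@H](O[Si](CC)(CC)CC)[C@@]21OC(=O)C([C@@H](CCC)O[Si](C)(C)C(C)(C)C)=C1O | intermediate
21 | dispiro bis(4-bromobutenolide), ring bis(OTES), side-chain bis(OTBS) | CCC[C@H](O[Si](C)(C)C(C)(C)C)C1=C(Br)[C@@]2(OC1=O)[C@H](O[Si](CC)(CC)CC)[C@@H](O[Si](CC)(CC)CC)[C@@]21OC(=O)C([C@@H](CCC)O[Si](C)(C)C(C)(C)C)=C1Br | intermediate
22 | ring trans-diol of the dispiro bis(4-bromobutenolide) | CCC[C@H](O[Si](C)(C)C(C)(C)C)C1=C(Br)[C@@]2(OC1=O)[C@H](O)[C@@H](O)[C@@]21OC(=O)C([C@@H](CCC)O[Si](C)(C)C(C)(C)C)=C1Br | intermediate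
23 | ring bis(triflate) of 22 | CCC[C@H](O[Si](C)(C)C(C)(C)C)C1=C(Br)[C@@]2(OC1=O)[C@H](OS(=O)(=O)C(F)(F)F)[C@@H](OS(=O)(=O)C(F)(F)F)[C@@]21OC(=O)C([C@@H](CCC)O[Si](C)(C)C(C)(C)C)=C1Br | intermediate
24 | tetrabromide bis(TBS ether) | CCC[C@H](O[Si](C)(C)C(C)(C)C)C1=C(Br)[C@@]2(OC1=O)[C@@H](Br)[C@H](Br)[C@@]21OC(=O)C([C@@H](CCC)O[Si](C)(C)C(C)(C)C)=C1Br | intermediate
25 | tetrabromide diol | CCC[C@H](O)C1=C(Br)[C@@]2(OC1=O)[C@@H](Br)[C@H](Br)[C@@]21OC(=O)C([C@@H](CCC)O)=C1Br | intermediate
26 | (5S,6S,11R,12R)-3-[(1S)-1-acetoxybutyl]-9-[(1R)-1-acetoxybutyl]-4,10,11,12-tetrabromo-1,7-dioxadispiro[4.0.4.2]dodeca-3,9-diene-2,8-dione | CCC[C@H](OC(C)=O)C1=C(Br)[C@@]2(OC1=O)[C@@H](Br)[C@H](Br)[C@@]21OC(=O)C([C@@H](CCC)OC(C)=O)=C1Br | target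

**Step count and risks**

Total step count: 18. Longest linear sequence: 15 steps (steps 1 to 7 and 11 to 18, from dianhydride 1).

The three steps most likely to fail:

1. Step 12. The peracid may add too slowly to the deactivated vinylogous-ester carbonyl, or the electron-rich sp2 carbon may migrate instead of the spiro carbon and give the isomeric enol lactones. The fallback removes the vinylogy before oxygen insertion and uses only known reactions; it sets out from 18 and comes back at 20. Hydrogen over Rh/Al2O3 in ethyl acetate at 1 atm saturates the two strained enol-ether double bonds without cleaving O-benzyl groups and gives the bis(3-benzyloxycyclobutanone) F1 (mixture of epimers at the new CH centres, which become planar again later). Oxidation of these ordinary strained ketones with mCPBA, a standard Baeyer–Villiger reaction of 3-alkoxycyclobutanones in which the quaternary spiro carbon migrates with retention, gives the bis(4-benzyloxy-γ-butyrolactone) F2. Hydrogenolysis (H2, Pd(OH)2/C) gives the bis(β-hydroxy lactone) F3, and Swern oxidation gives the β-keto lactones, that is bis-tetronic acid 20.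

2. Step 11. The hindered internal ynol ether may react too slowly, so that the ketene oligomerizes, and the two enantiomers may pair unfavourably, so that homochiral adducts prevail. The fallback orders the pairing; it sets out from 15 and 9 and comes back at 18. Lipase-catalysed acylation of 15 with vinyl acetate (kinetic resolution of a secondary propargylic alcohol) should leave the (S)-1-(benzyloxy)hex-1-yn-3-ol F4 and give the (R)-1-(benzyloxy)hex-1-yn-3-yl acetate F5 (sense expected from the usual empirical model and to be confirmed). K2CO3 in methanol converts F5 into the (R)-1-(benzyloxy)hex-1-yn-3-ol F6. Silylation as in step 10 gives the (S)-silyl ether F7 and the (R)-silyl ether F8. Diacid chloride 9 is then treated with one equivalent each of F7 and triethylamine to give the mono-cyclobutenone acid chloride F9. Its remaining acyl chloride, flanked by a quaternary spiro carbon, should form its ketene more slowly. F8 and the rest of the base are then added to the same flask to complete 18.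

3. Step 16. Backside attack at ring carbons flanked by a quaternary spiro carbon may be too slow, so that loss of triflate by elimination or skeletal rearrangement takes over. The fallback replaces sulfonate displacement by collapse of an alkoxyphosphonium bromide ion pair; it sets out from 21 and comes back at 24 and makes no new compound (F0). Triphenylphosphine dibromide (Ph3PBr2) in CH2Cl2 converts secondary trialkylsilyl ethers directly into bromides with inversion (Appel-type). The free diol, which under such conditions would close to an epoxide, never forms, and the bulkier TBS ethers react more slowly.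

**Further compounds**

F1 | step 12 | dispiro bis(3-benzyloxycyclobutanone), epimer mixture at the new CH centres | CCC[C@H](O[Si](C)(C)C(C)(C)C)C1C(OCc3ccccc3)[C@@]2(C1=O)[C@H](O[Si](CC)(CC)CC)[C@@H](O[Si](CC)(CC)CC)[C@@]21C(=O)C([C@@H](CCC)O[Si](C)(C)C(C)(C)C)C1OCc1ccccc1
F2 | step 12 | dispiro bis(4-benzyloxy-γ-butyrolactone) | CCC[C@H](O[Si](C)(C)C(C)(C)C)C1C(OCc3ccccc3)[C@@]2(OC1=O)[C@H](O[Si](CC)(CC)CC)[C@@H](O[Si](CC)(CC)CC)[C@@]21OC(=O)C([C@@H](CCC)O[Si](C)(C)C(C)(C)C)C1OCc1ccccc1
F3 | step 12 | dispiro bis(4-hydroxy-γ-butyrolactone) | CCC[C@H](O[Si](C)(C)C(C)(C)C)C1C(O)[C@@]2(OC1=O)[C@H](O[Si](CC)(CC)CC)[C@@H](O[Si](CC)(CC)CC)[C@@]21OC(=O)C([C@@H](CCC)O[Si](C)(C)C(C)(C)C)C1O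
F4 | step 11 | (S)-1-(benzyloxy)hex-1-yn-3-ol | CCC[C@H](O)C#COCc1ccccc1
F5 | step 11 | (R)-1-(benzyloxy)hex-1-yn-3-yl acetate | CCC[C@@H](OC(C)=O)C#COCc1ccccc1
F6 | step 11 | (R)-1-(benzyloxy)hex-1-yn-3-ol | CCC[C@@H](O)C#COCc1ccccc1
F7 | step 11 | (S)-1-(benzyloxy)-3-(tert-butyldimethylsilyloxy)hex-1-yne | CCC[C@H](O[Si](C)(C)C(C)(C)C)C#COCc1ccccc1
F8 | step 11 | (R)-1-(benzyloxy)-3-(tert-butyldimethylsilyloxy)hex-1-yne | CCC[C@@H](O[Si](C)(C)C(C)(C)C)C#COCc1ccccc1
F9 | step 11 | mono-cyclobutenone acid chloride (one spiro ring closed, one COCl left) | CCC[C@H](O[Si](C)(C)C(C)(C)C)C1=C(OCc3ccccc3)[C@@]2(C1=O)[C@H](O[Si](CC)(CC)CC)[C@@H](O[Si](CC)(CC)CC)[C@H]2C(Cl)=O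
F0 | step 16 | none | none
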